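Numbering the naphthalene so that C1 carries the ring C aryl group, C2 the ring D benzyl group and C3 the hydroxyl (ring A = C1–C4, C4a, C8a; ring B = C4a–C8a), the plan rests on the C4–C4a bond. C4 is an unsubstituted CH flanked by oxygenated C3 and ring B carbon C4a, so it maps onto the α-carbon of a β-keto ester and C4a onto a free ortho C–H of a syringyl ring. A manganese-mediated anodic oxidation couples these two nucleophilic carbons and closes ring A in one operation. The precursor is a benzyl 3-oxopentanoate carrying the ditosylated ring D benzyl at pentanoate C4 and O-benzylated rings B and C at C5.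

Key step: step 11

Remark: all sp3 stereocentres are racemic; step 10 should give both relative configurations at pentanoate C4/C5, and the mixture is carried on because both centres become sp2 in step 12; the SMILES of 19 and 20 show the diastereomer that corresponds to the trans tetralone, and the C1–aryl axis of 21–24 is drawn without configuration.

Step 1
Reactants: 1 syringaldehyde
Product: 2 4-(benzyloxy)-3,5-dimethoxybenzaldehyde
Conditions: BnBr, K2CO3, DMF, 60 °C
Reagents that add atoms: benzyl bromide, BrCc1ccccc1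
Why: Williamson etherification of the phenoxide with a benzylic bromide, to which the aldehyde is inert; benzyl is chosen so that this ether falls in the final hydrogenolysis.

Step 2
Reactants: 2 4-(benzyloxy)-3,5-dimethoxybenzaldehyde
Product: 3 ethyl (E)-3-[4-(benzyloxy)-3,5-dimethoxyphenyl]prop-2-enoate
Conditions: Ph3P=CHCO2Et, toluene, 90 °C
Reagents that add atoms: ethyl (triphenylphosphoranylidene)acetate, CCOC(=O)C=P(c1ccccc1)(c1ccccc1)c1ccccc1
Why: Wittig olefination with a stabilised ylide should give the E-cinnamate, and a minor Z isomer would not matter because the alkene is consumed in step 5.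

Step 3
Reactants: 4 4-bromo-3-methoxyphenol
Product: 5 4-(benzyloxy)-1-bromo-2-methoxybenzene
Conditions: BnBr, K2CO3, DMF, 60 °C
Reagents that add atoms: benzyl bromide, BrCc1ccccc1
Why: Williamson etherification masks the ring C phenol with the same hydrogenolysable group as ring B and leaves the aryl bromide untouched.

Step 4
Reactants: 5 4-(benzyloxy)-1-bromo-2-methoxybenzene
Product: 8 [4-(benzyloxy)-2-methoxyphenyl]boronic acid, via aryllithium 6 (not isolated), via lithium aryltriisopropoxyborate 7 (not isolated)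
Conditions: n-BuLi, THF, −78 °C; B(OiPr)3, −78 °C → rt; 1 M HCl
Reagents that add atoms: triisopropyl borate, CC(C)OB(OC(C)C)OC(C)C; water, O
Why: Bromine–lithium exchange at −78 °C is faster than benzylic deprotonation, and the aryllithium is trapped by the borate ester and hydrolysed to the boronic acid (lithiation–borylation).

Step 5
Reactants: 3 ethyl (E)-3-[4-(benzyloxy)-3,5-dimethoxyphenyl]prop-2-enoate; 8 [4-(benzyloxy)-2-methoxyphenyl]boronic acid
Product: 10 3-[4-(benzyloxy)-3,5-dimethoxyphenyl]-3-[4-(benzyloxy)-2-methoxyphenyl]propanoic acid (racemic), via ethyl 3,3-diarylpropanoate 9 (not isolated)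
Conditions: [Rh(OH)(cod)]2 (2.5 mol%), 8 (2 equiv), 1,4-dioxane/H2O 10:1, 60 °C; then LiOH·H2O, MeOH, 50 °C; 1 M HCl
Reagents that add atoms: lithium hydroxide, [Li+].[OH-]
Why: Hayashi–Miyaura 1,4-addition, in which the aryl group passes from boron to monovalent rhodium, inserts into the enoate and the rhodium enolate is protonated by water, forms the benzhydryl centre as a racemate (achiral diene ligand; the centre is erased in step 12), and saponification in the same flask lets acid 10 be separated from boron residues by extraction before any sulfonate is present.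

Step 6
Reactants: 10 3-[4-(benzyloxy)-3,5-dimethoxyphenyl]-3-[4-(benzyloxy)-2-methoxyphenyl]propanoic acid
Product: 13 benzyl 5-[4-(benzyloxy)-3,5-dimethoxyphenyl]-5-[4-(benzyloxy)-2-methoxyphenyl]-3-oxopentanoate (racemic), via acyl imidazolide 11 (not isolated), via acylmalonic half ester 12 (not isolated)
Conditions: CDI, THF, rt; then Mg(O2CCH2CO2Bn)2 (1 equiv, from BnO2CCH2CO2H and Mg(OEt)2 in THF), rt → 45 °C; 1 M HCl
Reagents that add atoms: benzyl hydrogen malonate (as its magnesium salt), O=C(O)CC(=O)OCc1ccccc1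
Why: Decarboxylative Claisen-type C-acylation of a magnesium malonate half ester by an acyl imidazolide runs under nearly neutral conditions and is applied here to an unbranched acid, where it is most reliable.

Step 7
Reactants: 14 3,4-dihydroxybenzaldehyde
Product: 15 4-formyl-1,2-phenylene bis(4-methylbenzenesulfonate)
Conditions: TsCl (2.3 equiv), Et3N, DMAP (cat.), CH2Cl2, 0 °C → rt
Reagents that add atoms: 4-methylbenzenesulfonyl chloride, Cc1ccc(cc1)S(Cl)(=O)=O
Why: Sulfonylation of both catechol hydroxyls gives sulfonates that withstand hydride, LDA, acetic acid and DDQ and that deactivate ring D toward oxidation and radical attack in step 11.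

Step 8
Reactants: 15 4-formyl-1,2-phenylene bis(4-methylbenzenesulfonate)
Product: 16 4-(hydroxymethyl)-1,2-phenylene bis(4-methylbenzenesulfonate)
Conditions: NaBH4, THF/MeOH, 0 °C
Reagents that add atoms: none
Why: Borohydride reduces the aldehyde chemoselectively, aryl sulfonates being inert to it at 0 °C.

Step 9
Reactants: 16 4-(hydroxymethyl)-1,2-phenylene bis(4-methylbenzenesulfonate)
Product: 17 4-(bromomethyl)-1,2-phenylene bis(4-methylbenzenesulfonate)
Conditions: PBr3 (0.4 equiv), CH2Cl2, 0 °C → rt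
Reagents that add atoms: phosphorus tribromide, BrP(Br)Br
Why: The benzylic alcohol is converted to the bromide by SN2 displacement of its phosphite ester, and nothing in the molecule is sensitive to the HBr formed.

Step 10
Reactants: 13 benzyl 5-[4-(benzyloxy)-3,5-dimethoxyphenyl]-5-[4-(benzyloxy)-2-methoxyphenyl]-3-oxopentanoate; 17 4-(bromomethyl)-1,2-phenylene bis(4-methylbenzenesulfonate)
Product: 19 benzyl (4S*,5S*)-5-[4-(benzyloxy)-3,5-dimethoxyphenyl]-5-[4-(benzyloxy)-2-methoxyphenyl]-4-{[3,4-bis(tosyloxy)phenyl]methyl}-3-oxopentanoate (racemic), via dilithium dienolate 18 (not isolated)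
Conditions: LDA (2.1 equiv), THF, −78 → 0 °C; then 17, −78 → 0 °C; aq. NH4Cl
Reagents that add atoms: none
Why: γ-Alkylation of a β-keto ester dianion places the benzylic bromide on the more basic terminal carbon (pentanoate C4) only, the new C4 centre forms next to C5 under substrate control alone (a mixture is acceptable because both centres are erased), and bringing in the sulfonates only at this point means no hydroxide meets them before step 13.

Step 11
Reactants: 19 benzyl (4S*,5S*)-5-[4-(benzyloxy)-3,5-dimethoxyphenyl]-5-[4-(benzyloxy)-2-methoxyphenyl]-4-{[3,4-bis(tosyloxy)phenyl]methyl}-3-oxopentanoate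
Product: 20 benzyl (3S*,4S*)-7-(benzyloxy)-4-[4-(benzyloxy)-2-methoxyphenyl]-3-{[3,4-bis(tosyloxy)phenyl]methyl}-2-hydroxy-6,8-dimethoxy-3,4-dihydronaphthalene-1-carboxylate (racemic, trans; enol form of the 2-tetralone-1-carboxylate; in target numbering the ester sits on C4 and the enol on C3)
Conditions: Mn(OAc)2·4H2O (20 mol%), KOAc (0.2 M), AcOH/MeCN 1:1, 60 °C, undivided cell, graphite anode, Pt cathode, 5 mA cm−2, ca. 2.1 F mol−1, Ar
Reagents that add atoms: none
Why: Trivalent manganese, made at the anode from divalent manganese, binds the enol of the β-keto ester and oxidises it to the electrophilic α-carbon radical (future C4), which adds to a syringyl ortho carbon (future C4a); the cyclohexadienyl radical is oxidised once more and loses a proton to restore ring B, while protons are reduced to H2 at the cathode. The closest known reaction type is the Mn(OAc)3-mediated oxidative cyclisation of 5-aryl-3-oxopentanoates to 2-tetralone-1-carboxylates, run here with the oxidant regenerated electrochemically as in manganese-mediated anodic reactions of β-dicarbonyl compounds. Ring A closes as a six-membered ring (C4–C3–C2–C1–C8a–C4a) by ortho homolytic aromatic substitution, a 6-exo attack with respect to the C4a–C5 bond of the arene. No stereocentre is created: C1 is untouched, and C2 can epimerise through the ketone and should settle trans to the C1 aryl group. The step needs ring B to be attacked in preference to rings C and D and the enol to be oxidised in preference to the aryl ethers: the two syringyl ortho carbons are equivalent and each lies ortho to one methoxy group and para to the other, the only free ortho carbon of ring C is meta to both its oxygens, ring D is deactivated by two sulfonates, and the low potential of the manganese couple keeps the anode below the oxidation potential of the arenes. Over-oxidation of 20 would lead to naphthoate 21, the product of the next step, so it does not cost material.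

Step 12
Reactants: 20 benzyl (3S*,4S*)-7-(benzyloxy)-4-[4-(benzyloxy)-2-methoxyphenyl]-3-{[3,4-bis(tosyloxy)phenyl]methyl}-2-hydroxy-6,8-dimethoxy-3,4-dihydronaphthalene-1-carboxylate
Product: 21 benzyl 7-(benzyloxy)-4-[4-(benzyloxy)-2-methoxyphenyl]-3-{[3,4-bis(tosyloxy)phenyl]methyl}-2-hydroxy-6,8-dimethoxynaphthalene-1-carboxylate
Conditions: DDQ (1.1 equiv), toluene, 0 °C → rt
Reagents that add atoms: none
Why: DDQ dehydrogenation (hydride abstraction from the doubly benzylic C1–H, then loss of the C2 proton) is driven by aromatisation of ring A, and one equivalent at low temperature should spare the benzyl ethers and the hydrogen-bonded naphthol.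

Step 13
Reactants: 21 benzyl 7-(benzyloxy)-4-[4-(benzyloxy)-2-methoxyphenyl]-3-{[3,4-bis(tosyloxy)phenyl]methyl}-2-hydroxy-6,8-dimethoxynaphthalene-1-carboxylate
Product: 22 benzyl 7-(benzyloxy)-4-[4-(benzyloxy)-2-methoxyphenyl]-3-[(3,4-dihydroxyphenyl)methyl]-2-hydroxy-6,8-dimethoxynaphthalene-1-carboxylate
Conditions: KOH (8 equiv), 1,4-dioxane/H2O 3:1, 90 °C, degassed, Ar; then 1 M HCl, 0 °C
Reagents that add atoms: none
Why: Hydroxide attacks sulfur and cleaves both aryl sulfonate S–O bonds, while the peri-flanked ester (deactivated as the naphtholate) and the benzyl ethers should persist; an alcohol-free medium rules out transesterification, and an ester cleaved by accident would only decarboxylate early to a compound that step 14 also converts into the target.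

Step 14
Reactants: 22 benzyl 7-(benzyloxy)-4-[4-(benzyloxy)-2-methoxyphenyl]-3-[(3,4-dihydroxyphenyl)methyl]-2-hydroxy-6,8-dimethoxynaphthalene-1-carboxylate
Product: 24 4-[(3,4-dihydroxyphenyl)methyl]-1-(4-hydroxy-2-methoxyphenyl)-5,7-dimethoxynaphthalene-3,6-diol (target CNP0000244.0; numbering as in the overview, benzyl at C2, aryl at C1), via naphthoic acid 23 (not isolated)
Conditions: H2 (1 atm), Pd/C (10%), THF/MeOH, rt; filter under Ar; then 70 °C
Reagents that add atoms: none
Why: Hydrogenolysis over Pd/C removes the two benzyl ethers and the benzyl ester under neutral conditions, and the liberated acid, ortho to the naphthol hydroxyl on an electron-rich ring, should lose CO2 on warming by ipso protonation (the known behaviour of 2-hydroxy-1-naphthoic acids), leaving C4–H.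

Compound list
1 | syringaldehyde | COc1cc(C=O)cc(OC)c1O | starting material
2 | 4-(benzyloxy)-3,5-dimethoxybenzaldehyde | COc1cc(C=O)cc(OC)c1OCc1ccccc1 | intermediate
3 | ethyl (E)-3-[4-(benzyloxy)-3,5-dimethoxyphenyl]prop-2-enoate | CCOC(=O)/C=C/c1cc(OC)c(OCc2ccccc2)c(OC)c1 | intermediate
4 | 4-bromo-3-methoxyphenol | COc1cc(O)ccc1Br | starting material
5 | 4-(benzyloxy)-1-bromo-2-methoxybenzene | COc1cc(OCc2ccccc2)ccc1Br | intermediate
6 | [4-(benzyloxy)-2-methoxyphenyl]lithium | [Li]c1ccc(OCc2ccccc2)cc1OC | intermediate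
7 | lithium [4-(benzyloxy)-2-methoxyphenyl]tri(propan-2-yloxy)borate | [Li+].COc1cc(OCc2ccccc2)ccc1[B-](OC(C)C)(OC(C)C)OC(C)C | intermediate
8 | [4-(benzyloxy)-2-methoxyphenyl]boronic acid | COc1cc(OCc2ccccc2)ccc1B(O)O | intermediate
9 | ethyl 3-[4-(benzyloxy)-3,5-dimethoxyphenyl]-3-[4-(benzyloxy)-2-methoxyphenyl]propanoate (racemic) | CCOC(=O)CC(c1ccc(OCc2ccccc2)cc1OC)c1cc(OC)c(OCc2ccccc2)c(OC)c1 | intermediate
10 | 3-[4-(benzyloxy)-3,5-dimethoxyphenyl]-3-[4-(benzyloxy)-2-methoxyphenyl]propanoic acid (racemic) | OC(=O)CC(c1ccc(OCc2ccccc2)cc1OC)c1cc(OC)c(OCc2ccccc2)c(OC)c1 | intermediate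
11 | 1-{3-[4-(benzyloxy)-3,5-dimethoxyphenyl]-3-[4-(benzyloxy)-2-methoxyphenyl]propanoyl}imidazole (racemic) | O=C(CC(c1ccc(OCc2ccccc2)cc1OC)c1cc(OC)c(OCc2ccccc2)c(OC)c1)n1ccnc1 | intermediate
12 | 2-[(benzyloxy)carbonyl]-5-[4-(benzyloxy)-3,5-dimethoxyphenyl]-5-[4-(benzyloxy)-2-methoxyphenyl]-3-oxopentanoic acid (present as its magnesium salt; mixture of stereoisomers) | OC(=O)C(C(=O)OCc1ccccc1)C(=O)CC(c1ccc(OCc2ccccc2)cc1OC)c1cc(OC)c(OCc2ccccc2)c(OC)c1 | intermediate
13 | benzyl 5-[4-(benzyloxy)-3,5-dimethoxyphenyl]-5-[4-(benzyloxy)-2-methoxyphenyl]-3-oxopentanoate (racemic) | O=C(OCc1ccccc1)CC(=O)CC(c1ccc(OCc2ccccc2)cc1OC)c1cc(OC)c(OCc2ccccc2)c(OC)c1 | intermediate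
14 | 3,4-dihydroxybenzaldehyde | O=Cc1ccc(O)c(O)c1 | starting material
15 | 4-formyl-1,2-phenylene bis(4-methylbenzenesulfonate) | O=Cc1ccc(OS(=O)(=O)c2ccc(C)cc2)c(OS(=O)(=O)c2ccc(C)cc2)c1 | intermediate
16 | 4-(hydroxymethyl)-1,2-phenylene bis(4-methylbenzenesulfonate) | OCc1ccc(OS(=O)(=O)c2ccc(C)cc2)c(OS(=O)(=O)c2ccc(C)cc2)c1 | intermediate
17 | 4-(bromomethyl)-1,2-phenylene bis(4-methylbenzenesulfonate) | BrCc1ccc(OS(=O)(=O)c2ccc(C)cc2)c(OS(=O)(=O)c2ccc(C)cc2)c1 | intermediate
18 | dilithium dienolate of 13 (deprotonated at pentanoate C2 and C4; racemic) | [Li+].[Li+].[O-]C(OCc1ccccc1)=CC([O-])=CC(c1ccc(OCc2ccccc2)cc1OC)c1cc(OC)c(OCc2ccccc2)c(OC)c1 | intermediate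
19 | benzyl (4S*,5S*)-5-[4-(benzyloxy)-3,5-dimethoxyphenyl]-5-[4-(benzyloxy)-2-methoxyphenyl]-4-{[3,4-bis(tosyloxy)phenyl]methyl}-3-oxopentanoate (racemic) | O=C(OCc1ccccc1)CC(=O)[C@@H](Cc1ccc(OS(=O)(=O)c2ccc(C)cc2)c(OS(=O)(=O)c2ccc(C)cc2)c1)[C@H](c1ccc(OCc2ccccc2)cc1OC)c1cc(OC)c(OCc2ccccc2)c(OC)c1 | intermediate
20 | benzyl (3S*,4S*)-7-(benzyloxy)-4-[4-(benzyloxy)-2-methoxyphenyl]-3-{[3,4-bis(tosyloxy)phenyl]methyl}-2-hydroxy-6,8-dimethoxy-3,4-dihydronaphthalene-1-carboxylate (racemic, trans) | O=C(OCc1ccccc1)C1=C(O)[C@@H](Cc2ccc(OS(=O)(=O)c3ccc(C)cc3)c(OS(=O)(=O)c3ccc(C)cc3)c2)[C@H](c2ccc(OCc3ccccc3)cc2OC)c2cc(OC)c(OCc3ccccc3)c(OC)c21 | intermediate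
21 | benzyl 7-(benzyloxy)-4-[4-(benzyloxy)-2-methoxyphenyl]-3-{[3,4-bis(tosyloxy)phenyl]methyl}-2-hydroxy-6,8-dimethoxynaphthalene-1-carboxylate | O=C(OCc1ccccc1)c1c(O)c(Cc2ccc(OS(=O)(=O)c3ccc(C)cc3)c(OS(=O)(=O)c3ccc(C)cc3)c2)c(-c2ccc(OCc3ccccc3)cc2OC)c2cc(OC)c(OCc3ccccc3)c(OC)c12 | intermediate
22 | benzyl 7-(benzyloxy)-4-[4-(benzyloxy)-2-methoxyphenyl]-3-[(3,4-dihydroxyphenyl)methyl]-2-hydroxy-6,8-dimethoxynaphthalene-1-carboxylate | O=C(OCc1ccccc1)c1c(O)c(Cc2ccc(O)c(O)c2)c(-c2ccc(OCc3ccccc3)cc2OC)c2cc(OC)c(OCc3ccccc3)c(OC)c12 | intermediate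
23 | 3-[(3,4-dihydroxyphenyl)methyl]-2,7-dihydroxy-4-(4-hydroxy-2-methoxyphenyl)-6,8-dimethoxynaphthalene-1-carboxylic acid | O=C(O)c1c(O)c(Cc2ccc(O)c(O)c2)c(-c2ccc(O)cc2OC)c2cc(OC)c(O)c(OC)c12 | intermediate
24 | 4-[(3,4-dihydroxyphenyl)methyl]-1-(4-hydroxy-2-methoxyphenyl)-5,7-dimethoxynaphthalene-3,6-diol... named in target numbering: 2-(3,4-dihydroxybenzyl)-1-(4-hydroxy-2-methoxyphenyl)-5,7-dimethoxynaphthalene-3,6-diol (CNP0000244.0) | COc1cc(O)ccc1-c1c(Cc2ccc(O)c(O)c2)c(O)cc2c(OC)c(O)c(OC)cc12 | target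

Total step count: 14. Longest linear sequence: 9 steps (steps 1, 2, 5, 6, 10, 11, 12, 13, 14, from syringaldehyde; the branch from 4-bromo-3-methoxyphenol is equally long).

Steps most likely to fail

Step 11. The anode may oxidise the electron-rich aryl ethers directly, the radical may dimerise or attack ring C or ring D, or the electrode may passivate. The fallback forms the same C4–C4a bond through a metal carbenoid and sets out from 19. Diazo transfer (4-acetamidobenzenesulfonyl azide, Et3N, MeCN, rt; Regitz diazo transfer) should give benzyl (4S*,5S*)-5-[4-(benzyloxy)-3,5-dimethoxyphenyl]-5-[4-(benzyloxy)-2-methoxyphenyl]-4-{[3,4-bis(tosyloxy)phenyl]methyl}-2-diazo-3-oxopentanoate F1. Treatment with Rh2(OAc)4 (1 mol%, a divalent rhodium carboxylate) in CH2Cl2 at rt should generate the electrophilic carbenoid, which undergoes intramolecular aromatic substitution at the most nucleophilic ortho carbon (ring B), a known route from aryl-tethered diazo keto esters to 2-tetralone-1-carboxylates. No C–H bond is placed for a competing five-membered insertion. The fallback returns to the route at 20.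

Step 10. Dianion formation may be incomplete, the strongly basic dianion may attack a sulfonate sulfur, or alkylation at the hindered γ-carbon may be slow and give way to O-alkylation. The fallback alkylates one stage earlier and sets out from acid 10. LDA (2.2 equiv, THF, 0 °C) should give the dilithium enediolate of 10 F2. Alkylation with 17 (−78 °C → rt; carboxylic acid dianion alkylation) should give (2S*,3S*)-3-[4-(benzyloxy)-3,5-dimethoxyphenyl]-3-[4-(benzyloxy)-2-methoxyphenyl]-2-{[3,4-bis(tosyloxy)phenyl]methyl}propanoic acid F3 as a diastereomer mixture. CDI in THF should convert it into the acyl imidazolide of F3 F4, and Mg(O2CCH2CO2Bn)2 at 45 °C (longer reaction time for the branched acyl donor) should give the acylmalonic half ester F5, which loses CO2 on acidic work-up. The acid is thus never exposed to hydroxide after the sulfonates are in place. The fallback returns to the route at 19.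

Step 5. Protodeboronation of the electron-rich, ortho-substituted boronic acid may outrun insertion of the electron-rich, poorly electrophilic cinnamate. The fallback needs neither boron nor rhodium and sets out from aldehyde 2 and bromide 5. Knoevenagel condensation of 2 with Meldrum's acid (piperidine/AcOH cat., toluene, rt) should give 5-[4-(benzyloxy)-3,5-dimethoxybenzylidene]-2,2-dimethyl-1,3-dioxane-4,6-dione F6. Bromide 5 with Mg in THF should give [4-(benzyloxy)-2-methoxyphenyl]magnesium bromide F7, which adds 1,4 to F6 without a catalyst (THF, 0 °C) to give 5-{[4-(benzyloxy)-3,5-dimethoxyphenyl][4-(benzyloxy)-2-methoxyphenyl]methyl}-2,2-dimethyl-1,3-dioxane-4,6-dione F8. Heating in DMF/H2O 10:1 at 100 °C should open the dioxanedione to 2-{[4-(benzyloxy)-3,5-dimethoxyphenyl][4-(benzyloxy)-2-methoxyphenyl]methyl}propanedioic acid F9, which decarboxylates in the same flask. The fallback returns to the route at 10.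

Further compounds
F1 | step 11 | benzyl (4S*,5S*)-5-[4-(benzyloxy)-3,5-dimethoxyphenyl]-5-[4-(benzyloxy)-2-methoxyphenyl]-4-{[3,4-bis(tosyloxy)phenyl]methyl}-2-diazo-3-oxopentanoate (racemic) | [N-]=[N+]=C(C(=O)OCc1ccccc1)C(=O)[C@@H](Cc1ccc(OS(=O)(=O)c2ccc(C)cc2)c(OS(=O)(=O)c2ccc(C)cc2)c1)[C@H](c1ccc(OCc2ccccc2)cc1OC)c1cc(OC)c(OCc2ccccc2)c(OC)c1
F2 | step 10 | dilithium enediolate of 10 (racemic) | [Li+].[Li+].[O-]C([O-])=CC(c1ccc(OCc2ccccc2)cc1OC)c1cc(OC)c(OCc2ccccc2)c(OC)c1
F3 | step 10 | (2S*,3S*)-3-[4-(benzyloxy)-3,5-dimethoxyphenyl]-3-[4-(benzyloxy)-2-methoxyphenyl]-2-{[3,4-bis(tosyloxy)phenyl]methyl}propanoic acid (racemic) | OC(=O)[C@@H](Cc1ccc(OS(=O)(=O)c2ccc(C)cc2)c(OS(=O)(=O)c2ccc(C)cc2)c1)[C@H](c1ccc(OCc2ccccc2)cc1OC)c1cc(OC)c(OCc2ccccc2)c(OC)c1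
F4 | step 10 | acyl imidazolide of F3 (racemic) | O=C([C@@H](Cc1ccc(OS(=O)(=O)c2ccc(C)cc2)c(OS(=O)(=O)c2ccc(C)cc2)c1)[C@H](c1ccc(OCc2ccccc2)cc1OC)c1cc(OC)c(OCc2ccccc2)c(OC)c1)n1ccnc1
F5 | step 10 | 2-[(benzyloxy)carbonyl]-5-[4-(benzyloxy)-3,5-dimethoxyphenyl]-5-[4-(benzyloxy)-2-methoxyphenyl]-4-{[3,4-bis(tosyloxy)phenyl]methyl}-3-oxopentanoic acid (as its magnesium salt; racemic at C4/C5) | OC(=O)C(C(=O)OCc1ccccc1)C(=O)[C@@H](Cc1ccc(OS(=O)(=O)c2ccc(C)cc2)c(OS(=O)(=O)c2ccc(C)cc2)c1)[C@H](c1ccc(OCc2ccccc2)cc1OC)c1cc(OC)c(OCc2ccccc2)c(OC)c1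
F6 | step 5 | 5-[4-(benzyloxy)-3,5-dimethoxybenzylidene]-2,2-dimethyl-1,3-dioxane-4,6-dione | CC1(C)OC(=O)C(=Cc2cc(OC)c(OCc3ccccc3)c(OC)c2)C(=O)O1
F7 | step 5 | [4-(benzyloxy)-2-methoxyphenyl]magnesium bromide | COc1cc(OCc2ccccc2)ccc1[Mg]Br
F8 | step 5 | 5-{[4-(benzyloxy)-3,5-dimethoxyphenyl][4-(benzyloxy)-2-methoxyphenyl]methyl}-2,2-dimethyl-1,3-dioxane-4,6-dione (racemic) | CC1(C)OC(=O)C(C(c2ccc(OCc3ccccc3)cc2OC)c2cc(OC)c(OCc3ccccc3)c(OC)c2)C(=O)O1
F9 | step 5 | 2-{[4-(benzyloxy)-3,5-dimethoxyphenyl][4-(benzyloxy)-2-methoxyphenyl]methyl}propanedioic acid (racemic) | OC(=O)C(C(O)=O)C(c1ccc(OCc2ccccc2)cc1OC)c1cc(OC)c(OCc2ccccc2)c(OC)c1
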